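**Retrosynthetic overview** (upper unit: rings A, B, C; lower unit: rings D, E, F)
- Target ⇐ global O-debenzylation; the upper C3–OH and C4–H come from hydroboration–oxidation of a 2-aryl-4-(gallocatechin-8-yl)-2H-chromene, which sets C3 and C4 anti to the C2 aryl group in one step.
- Chromene ring C (formed last) ⇐ C4–C4a Friedel–Crafts closure of a dithiane-derived thionium ion onto ring A; ring A and the O1–C2 bond ⇐ Mitsunobu inversion with 3-(benzyloxy)phenol.
- Key C3–C4 bond ⇐ C8-dithianyl carbanion of the lower unit (acyl anion equivalent, future C4) + CH2 of an (S)-aryloxirane (future C3): two innately electrophilic carbons joined by polarity reversal.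
- C8–C4 link ⇐ dithienium substitution on hexa-O-benzyl-(+)-gallocatechin, so the interflavan bond exists before the upper heterocycle; epoxide ⇐ 3,4,5-tris(benzyloxy)benzaldehyde (Corey–Chaykovsky, hydrolytic kinetic resolution).
- Ring order: D, E, F from the natural flavanol; ring B from the aldehyde; ring A from the phenol; ring C closed last.

Assumption: (+)-gallocatechin (2R,3S) is bought as the natural product (it is the costliest starting material); the other starting materials are catalogue chemicals.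

**Step 1**
Reactants: 1 (+)-gallocatechin [(2R,3S)-2-(3,4,5-trihydroxyphenyl)chromane-3,5,7-triol]
Product: 2 hexa-O-benzyl-(+)-gallocatechin [(2R,3S)-3,5,7-tris(benzyloxy)-2-[3,4,5-tris(benzyloxy)phenyl]chromane]
Conditions: BnBr (7 equiv), NaH (7 equiv), DMF, −20 °C → rt
Reagents that add atoms: benzyl bromide, BrCc1ccccc1
Why: Williamson etherification caps the five phenols and the 3-OH so that the later organolithium, Mitsunobu and borane steps meet no acidic protons; no stereocentre is touched.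

**Step 2**
Reactants: 2 hexa-O-benzyl-(+)-gallocatechin
Product: 3 (2R,3S)-3,5,7-tris(benzyloxy)-8-(1,3-dithian-2-yl)-2-[3,4,5-tris(benzyloxy)phenyl]chromane
Conditions: 1,3-dithiane, Ph3CBF4, CH2Cl2, reflux; cool to −40 °C, add 2 and 2,6-di-tert-butyl-4-methylpyridine, → 0 °C
Reagents that add atoms: 1,3-dithiane, C1CSCSC1
Why: Electrophilic aromatic substitution with Corey's 1,3-dithian-2-ylium ion (made in the flask by hydride abstraction) should go to C8 of ring D, the less hindered nucleophilic site that NBS also takes in 5,7-di-O-benzylflavans, and installs the future C4 already masked as an acyl anion precursor.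

**Step 3**
Reactants: 4 3,4,5-tris(benzyloxy)benzaldehyde
Product: 5 rac-2-[3,4,5-tris(benzyloxy)phenyl]oxirane
Conditions: Me3SI, KOH, MeCN (trace H2O), 60 °C
Reagents that add atoms: trimethylsulfonium iodide, C[S+](C)C.[I-]
Why: Corey–Chaykovsky epoxidation, in which the sulfonium methylide adds to the aldehyde and closes to the terminal epoxide (racemic).

**Step 4**
Reactants: 5 rac-2-[3,4,5-tris(benzyloxy)phenyl]oxirane
Product: 6 (2S)-2-[3,4,5-tris(benzyloxy)phenyl]oxirane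
Conditions: (S,S)-[N,N'-bis(3,5-di-tert-butylsalicylidene)cyclohexane-1,2-diaminato]cobalt acetate (trivalent cobalt, 1 mol %), H2O (0.55 equiv), THF, 0 °C → rt
Reagents that add atoms: none
Why: Jacobsen hydrolytic kinetic resolution with the catalyst antipode that hydrolyses the (R)-epoxide, so the (S)-epoxide is recovered in high ee (at most 50 %) and carries the one stereocentre that is later relayed to the whole upper unit.

**Step 5**
Reactants: 3 (2R,3S)-3,5,7-tris(benzyloxy)-8-(1,3-dithian-2-yl)-2-[3,4,5-tris(benzyloxy)phenyl]chromane; 6 (2S)-2-[3,4,5-tris(benzyloxy)phenyl]oxirane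
Product: 8 (1R)-2-{2-[(2R,3S)-3,5,7-tris(benzyloxy)-2-[3,4,5-tris(benzyloxy)phenyl]chroman-8-yl]-1,3-dithian-2-yl}-1-[3,4,5-tris(benzyloxy)phenyl]ethan-1-ol, via lithio-dithiane 7 (not isolated)
Conditions: n-BuLi, THF/DMPU, −78 → −20 °C; then 6, −78 °C → rt; then H2O
Reagents that add atoms: none
Why: Corey–Seebach reaction, in which carbanion 7 (acyl anion equivalent, future C4) opens the epoxide at its unhindered CH2 (future C3) and so joins two innately electrophilic carbons; the carbinol carbon is not attacked and keeps the arrangement of 6 (R only through the priority change).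

**Step 6**
Reactants: 8 the (1R)-alcohol from step 5; 9 3-(benzyloxy)phenol
Product: 10 (2R,3S)-3,5,7-tris(benzyloxy)-8-{2-[(2S)-2-[3-(benzyloxy)phenoxy]-2-[3,4,5-tris(benzyloxy)phenyl]ethyl]-1,3-dithian-2-yl}-2-[3,4,5-tris(benzyloxy)phenyl]chromane
Conditions: PPh3, DIAD, toluene, 0 °C → rt
Reagents that add atoms: none
Why: Mitsunobu etherification, in which the phenol displaces the activated benzylic oxygen by SN2 with inversion, giving the (S)-aryl ether that is the O1–C2 bond and the C2 configuration of the upper unit.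

**Step 7**
Reactants: 10 the (S)-aryl ether dithiane from step 6
Product: 12 (2R,3S)-3,5,7-tris(benzyloxy)-8-{(2S)-7-(benzyloxy)-2-[3,4,5-tris(benzyloxy)phenyl]-2H-chromen-4-yl}-2-[3,4,5-tris(benzyloxy)phenyl]chromane, via ring-closed sulfide 11 (not isolated)
Conditions: Me2S(SMe)BF4 (DMTSF, 2.3 equiv), 2,6-di-tert-butyl-4-methylpyridine (3 equiv), CH2Cl2, −40 → 0 °C
Reagents that add atoms: none
Why: Proposed new method: MeS+ transfer to one dithiane sulfur opens the ring to a C4 thionium ion that ring A attacks intramolecularly (six-membered closure, para to OBn and ortho to O1) to give 11, and a second sulfenylation lets the tertiary doubly benzylic C–S bond ionise and lose H3 (E1) to the C3=C4 alkene while the buffered, enolisation-free medium leaves C2 untouched; the closest known chemistry is the Trost DMTSF thionium-ion Friedel–Crafts cyclisation of dithioacetals.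

**Step 8**
Reactants: 12 the 2,4-diaryl-2H-chromene from step 7
Product: 14 (2R,3S,4S)-7-(benzyloxy)-4-[(2R,3S)-3,5,7-tris(benzyloxy)-2-[3,4,5-tris(benzyloxy)phenyl]chroman-8-yl]-2-[3,4,5-tris(benzyloxy)phenyl]chroman-3-ol, via alkylborane 13 (not isolated)
Conditions: BH3·THF, THF, 0 °C → rt; then NaOH, H2O2, 0 °C → rt
Reagents that add atoms: hydrogen peroxide, OO
Why: Brown hydroboration–oxidation, in which BH3 adds syn and anti-Markovnikov (B to C3, H to the diaryl-substituted C4) from the face opposite the C2 aryl group, as known for flav-3-enes, and C–B oxidation with retention gives the 2,3-trans-3,4-trans (2R,3S,4S) array.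

**Step 9**
Reactants: 14 the deca-O-benzyl dimer from step 8
Product: 15 robinetinidol-(4alpha,8)-gallocatechin
Conditions: H2 (1 atm), Pd(OH)2/C, THF/MeOH, rt
Reagents that add atoms: none
Why: Catalytic hydrogenolysis of the ten benzyl ethers, as in procyanidin syntheses, leaves the C2–O1 bonds and all five stereocentres untouched.

**Compound list**
1 | (+)-gallocatechin | Oc1cc(O)c2c(c1)O[C@H](c1cc(O)c(O)c(O)c1)[C@@H](O)C2 | starting material
2 | hexa-O-benzyl-(+)-gallocatechin | C(c1ccccc1)Oc1cc(OCc2ccccc2)c2c(c1)O[C@H](c1cc(OCc3ccccc3)c(OCc3ccccc3)c(OCc3ccccc3)c1)[C@@H](OCc1ccccc1)C2 | intermediate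
3 | 8-(1,3-dithian-2-yl) derivative of 2 | C1CSC(SC1)c1c(OCc2ccccc2)cc(OCc2ccccc2)c2c1O[C@H](c1cc(OCc3ccccc3)c(OCc3ccccc3)c(OCc3ccccc3)c1)[C@@H](OCc1ccccc1)C2 | intermediate
4 | 3,4,5-tris(benzyloxy)benzaldehyde | O=Cc1cc(OCc2ccccc2)c(OCc2ccccc2)c(OCc2ccccc2)c1 | starting material
5 | rac-2-[3,4,5-tris(benzyloxy)phenyl]oxirane | C1OC1c1cc(OCc2ccccc2)c(OCc2ccccc2)c(OCc2ccccc2)c1 | intermediate
6 | (2S)-2-[3,4,5-tris(benzyloxy)phenyl]oxirane | C1O[C@H]1c1cc(OCc2ccccc2)c(OCc2ccccc2)c(OCc2ccccc2)c1 | intermediate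
7 | lithio-dithiane: 3 with lithium on the dithiane carbon between the sulfurs | [Li]C1(SCCCS1)c1c(OCc2ccccc2)cc(OCc2ccccc2)c2c1O[C@H](c1cc(OCc3ccccc3)c(OCc3ccccc3)c(OCc3ccccc3)c1)[C@@H](OCc1ccccc1)C2 | intermediate (not isolated)
8 | (1R)-2-{2-[lower unit-8-yl]-1,3-dithian-2-yl}-1-[3,4,5-tris(benzyloxy)phenyl]ethan-1-ol | O[C@@H](c1cc(OCc2ccccc2)c(OCc2ccccc2)c(OCc2ccccc2)c1)CC1(SCCCS1)c1c(OCc2ccccc2)cc(OCc2ccccc2)c2c1O[C@H](c1cc(OCc3ccccc3)c(OCc3ccccc3)c(OCc3ccccc3)c1)[C@@H](OCc1ccccc1)C2 | intermediate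
9 | 3-(benzyloxy)phenol | Oc1cccc(OCc2ccccc2)c1 | starting material
10 | (S)-3-(benzyloxy)phenyl ether of 8 (inverted carbinol centre) | C(c1ccccc1)Oc1cccc(c1)O[C@H](c1cc(OCc2ccccc2)c(OCc2ccccc2)c(OCc2ccccc2)c1)CC1(SCCCS1)c1c(OCc2ccccc2)cc(OCc2ccccc2)c2c1O[C@H](c1cc(OCc3ccccc3)c(OCc3ccccc3)c(OCc3ccccc3)c1)[C@@H](OCc1ccccc1)C2 | intermediate
11 | (2S)-7-(benzyloxy)-4-{[3-(methyldisulfanyl)propyl]sulfanyl}-4-[lower unit-8-yl]-2-[3,4,5-tris(benzyloxy)phenyl]chromane (both C4 epimers) | C(c1ccccc1)Oc1ccc2c(c1)O[C@H](c1cc(OCc3ccccc3)c(OCc3ccccc3)c(OCc3ccccc3)c1)CC2(SCCCSSC)c1c(OCc2ccccc2)cc(OCc2ccccc2)c2c1O[C@H](c1cc(OCc3ccccc3)c(OCc3ccccc3)c(OCc3ccccc3)c1)[C@@H](OCc1ccccc1)C2 | intermediate (not isolated)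
12 | (2S)-7-(benzyloxy)-4-[lower unit-8-yl]-2-[3,4,5-tris(benzyloxy)phenyl]-2H-chromene | C(c1ccccc1)Oc1ccc2c(c1)O[C@H](c1cc(OCc3ccccc3)c(OCc3ccccc3)c(OCc3ccccc3)c1)C=C2c1c(OCc2ccccc2)cc(OCc2ccccc2)c2c1O[C@H](c1cc(OCc3ccccc3)c(OCc3ccccc3)c(OCc3ccccc3)c1)[C@@H](OCc1ccccc1)C2 | intermediate
13 | alkylborane: 14 with BH2 in place of the upper 3-OH (same spatial arrangement) | C(c1ccccc1)Oc1ccc2c(c1)O[C@H](c1cc(OCc3ccccc3)c(OCc3ccccc3)c(OCc3ccccc3)c1)[C@@H](B)[C@@H]2c1c(OCc2ccccc2)cc(OCc2ccccc2)c2c1O[C@H](c1cc(OCc3ccccc3)c(OCc3ccccc3)c(OCc3ccccc3)c1)[C@@H](OCc1ccccc1)C2 | intermediate (not isolated)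
14 | deca-O-benzyl robinetinidol-(4alpha,8)-gallocatechin (upper 3-OH free; 2R,3S,4S upper; 2R,3S lower) | C(c1ccccc1)Oc1ccc2c(c1)O[C@H](c1cc(OCc3ccccc3)c(OCc3ccccc3)c(OCc3ccccc3)c1)[C@@H](O)[C@@H]2c1c(OCc2ccccc2)cc(OCc2ccccc2)c2c1O[C@H](c1cc(OCc3ccccc3)c(OCc3ccccc3)c(OCc3ccccc3)c1)[C@@H](OCc1ccccc1)C2 | intermediate
15 | robinetinidol-(4alpha,8)-gallocatechin | Oc1ccc2c(c1)O[C@H](c1cc(O)c(O)c(O)c1)[C@@H](O)[C@@H]2c1c(O)cc(O)c2c1O[C@H](c1cc(O)c(O)c(O)c1)[C@@H](O)C2 | target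

("lower unit-8-yl" = (2R,3S)-3,5,7-tris(benzyloxy)-2-[3,4,5-tris(benzyloxy)phenyl]chroman-8-yl.)

**Step count and risks**
Total steps: 9. Longest linear sequence: 7 (steps 1, 2, 5, 6, 7, 8, 9).

Three steps most likely to fail:

- **Step 5** (deprotonation and alkylation of a di-ortho-alkoxy aryl dithiane). Fallback, setting out from 6: the epoxide is opened instead by the lithium salt of parent 1,3-dithiane (n-BuLi, THF), which keeps the same reversed-polarity C3–C4 bond and gives the dithianyl alcohol F4. Mitsunobu etherification with 9 gives the (S)-aryl ether F5. Hydride abstraction from its dithiane C–H with Ph3CBF4 gives the dithienium salt F6, which arene 2 captures at C8 (−40 °C, hindered pyridine base) to come back to the route at 10.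

- **Step 7** (thionium cyclisation; risks are sulfenylation of ring D, loss of the allylic aryloxide, or a thionium too stabilised to cyclise). Fallback, setting out from 10: Hg(ClO4)2/CaCO3 in aqueous THF unmasks the β-aryloxy ketone F7, and a Bi(OTf)3-catalysed Friedel–Crafts cyclodehydration at −20 °C closes ring C through the carbonyl instead of sulfur activation, coming back to the route at 12.

- **Step 2** (C8 versus C6 selectivity and tolerance of the cationic reagent). Fallback, setting out from 2: NBS in CH2Cl2 at −78 °C gives the 8-bromide F1 with the documented C8 selectivity. Bromine–lithium exchange with n-BuLi gives the 8-lithio species F2, and a DMF quench gives the 8-carbaldehyde F3. Thioacetalisation with propane-1,3-dithiol and BF3·OEt2 comes back to the route at 3.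

**Further compounds**
F1 | step 2 | (2R,3S)-3,5,7-tris(benzyloxy)-8-bromo-2-[3,4,5-tris(benzyloxy)phenyl]chromane | Brc1c(OCc2ccccc2)cc(OCc2ccccc2)c2c1O[C@H](c1cc(OCc3ccccc3)c(OCc3ccccc3)c(OCc3ccccc3)c1)[C@@H](OCc1ccccc1)C2
F2 | step 2 | 8-lithio analogue of F1 | [Li]c1c(OCc2ccccc2)cc(OCc2ccccc2)c2c1O[C@H](c1cc(OCc3ccccc3)c(OCc3ccccc3)c(OCc3ccccc3)c1)[C@@H](OCc1ccccc1)C2
F3 | step 2 | (2R,3S)-3,5,7-tris(benzyloxy)-2-[3,4,5-tris(benzyloxy)phenyl]chromane-8-carbaldehyde | O=Cc1c(OCc2ccccc2)cc(OCc2ccccc2)c2c1O[C@H](c1cc(OCc3ccccc3)c(OCc3ccccc3)c(OCc3ccccc3)c1)[C@@H](OCc1ccccc1)C2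
F4 | step 5 | (1R)-2-(1,3-dithian-2-yl)-1-[3,4,5-tris(benzyloxy)phenyl]ethan-1-ol | O[C@@H](c1cc(OCc2ccccc2)c(OCc2ccccc2)c(OCc2ccccc2)c1)CC1SCCCS1
F5 | step 5 | 2-{(2S)-2-[3-(benzyloxy)phenoxy]-2-[3,4,5-tris(benzyloxy)phenyl]ethyl}-1,3-dithiane | C(c1ccccc1)Oc1cccc(c1)O[C@H](c1cc(OCc2ccccc2)c(OCc2ccccc2)c(OCc2ccccc2)c1)CC1SCCCS1
F6 | step 5 | 2-{(2S)-2-[3-(benzyloxy)phenoxy]-2-[3,4,5-tris(benzyloxy)phenyl]ethyl}-1,3-dithian-2-ylium tetrafluoroborate | C(c1ccccc1)Oc1cccc(c1)O[C@H](c1cc(OCc2ccccc2)c(OCc2ccccc2)c(OCc2ccccc2)c1)C[C+]1SCCCS1.F[B-](F)(F)F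
F7 | step 7 | (3S)-3-[3-(benzyloxy)phenoxy]-1-[(2R,3S)-3,5,7-tris(benzyloxy)-2-[3,4,5-tris(benzyloxy)phenyl]chroman-8-yl]-3-[3,4,5-tris(benzyloxy)phenyl]propan-1-one | C(c1ccccc1)Oc1cccc(c1)O[C@H](c1cc(OCc2ccccc2)c(OCc2ccccc2)c(OCc2ccccc2)c1)CC(=O)c1c(OCc2ccccc2)cc(OCc2ccccc2)c2c1O[C@H](c1cc(OCc3ccccc3)c(OCc3ccccc3)c(OCc3ccccc3)c1)[C@@H](OCc1ccccc1)C2
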